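**Retrosynthetic overview**

1. The target is the C5 gem-diprenylated, dearomatised form of a 7-isovaleryl-4,6-dihydroxy-2,3-dihydrobenzofuran (ring A carbocycle, ring B dihydrofuran). The last disconnection is the two C5–prenyl bonds, formed by dearomative double C-alkylation.
2. The strategy rests on this feature: ring B is attached to two neighbouring carbons of ring A through O1–C7a and C3–C3a, and its O1–C2H(CMe2OH)–C3H2 chain is atom for atom a terminal epoxide. Both bonds are therefore cut at once, giving an aryl iodide (iodine on C7a, free C–H on C3a, isovaleryl on C7) and an (R)-epoxide.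
3. The aryl iodide comes from 1-iodo-3,5-dimethoxybenzene by Friedel–Crafts acylation, followed by exchange of the methyl ethers for benzyl ethers, so that the later unmasking is a neutral hydrogenolysis and not a double thiolate demethylation. The epoxide comes from methyl (R)-glycerate acetonide, with the tertiary alcohol carried as a benzyl ether.
4. Ring order: ring A is bought as an arene, ring B is closed in the palladium/norbornene annulation, and ring A is dearomatised in the last step. The single stereocentre C2 comes from the chiral pool and no step breaks a bond to it.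

Key step: step 8

Remark: the target is a cyclic β-tricarbonyl compound; the route aims at the drawn tautomer (4-oxo, 6-hydroxy), which equilibrates with its other enol forms and is treated as one compound.

**Step 1**
Reactants: 1 1-iodo-3,5-dimethoxybenzene; 2 3-methylbutanoyl chloride
Product: 3 1-(2-iodo-4,6-dimethoxyphenyl)-3-methylbutan-1-one
Conditions: AlCl3 (1.2 equiv), CH2Cl2, 0 °C
Reagents that add atoms: none
Why: Friedel–Crafts acylation, in which the acylium ion should enter at the carbon para to one methoxy group and ortho to the other (next to iodine) rather than at the more crowded carbon between the two methoxy groups, while iodine sits meta to both donors and is not prone to ipso attack.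

**Step 2**
Reactants: 3 1-(2-iodo-4,6-dimethoxyphenyl)-3-methylbutan-1-one
Product: 4 1-(2,4-dihydroxy-6-iodophenyl)-3-methylbutan-1-one
Conditions: BBr3 (4 equiv), CH2Cl2, −78 °C to rt; then H2O
Reagents that add atoms: none
Why: Lewis-acid ether cleavage with BBr3 is the standard exhaustive demethylation of acylphloroglucinol-type methyl ethers, and the aryl iodide and the ketone are inert to it.

**Step 3**
Reactants: 4 1-(2,4-dihydroxy-6-iodophenyl)-3-methylbutan-1-one
Product: 5 1-[2,4-bis(benzyloxy)-6-iodophenyl]-3-methylbutan-1-one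
Conditions: BnBr (2.5 equiv), K2CO3 (3 equiv), DMF, 70 °C
Reagents that add atoms: benzyl bromide, BrCc1ccccc1
Why: Williamson ether synthesis in a polar aprotic solvent should O-benzylate both phenoxides (the ketone-chelated one needs the heating), giving ethers that survive carbonate and palladium and are later removed without acid or nucleophile.

**Step 4**
Reactants: 6 methyl (4R)-2,2-dimethyl-1,3-dioxolane-4-carboxylate
Product: 7 2-[(4R)-2,2-dimethyl-1,3-dioxolan-4-yl]propan-2-ol
Conditions: MeMgBr (3 equiv), THF, 0 °C to rt (ester added to the Grignard reagent)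
Reagents that add atoms: methylmagnesium bromide, C[Mg]Br
Why: Double Grignard addition to the ester builds the tertiary carbinol without touching any bond at C4, so the (R) centre is kept, and inverse addition at low temperature limits enolisation of the intermediate ketone.

**Step 5**
Reactants: 7 2-[(4R)-2,2-dimethyl-1,3-dioxolan-4-yl]propan-2-ol
Product: 8 (4R)-4-[2-(benzyloxy)propan-2-yl]-2,2-dimethyl-1,3-dioxolane
Conditions: NaH, BnBr, Bu4NI (cat.), THF–DMF, 0 to 50 °C
Reagents that add atoms: benzyl bromide, BrCc1ccccc1
Why: Williamson etherification of the tertiary sodium alkoxide with the reactive benzylic halide caps the alcohol with a group that cannot migrate to the neighbouring oxygen and cannot take part in a Payne rearrangement once the epoxide is made.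

**Step 6**
Reactants: 8 (4R)-4-[2-(benzyloxy)propan-2-yl]-2,2-dimethyl-1,3-dioxolane
Product: 9 (2R)-3-(benzyloxy)-3-methylbutane-1,2-diol
Conditions: AcOH–H2O (4:1), 40 °C
Reagents that add atoms: none
Why: Acid-catalysed acetal hydrolysis removes the terminal isopropylidene group under conditions too mild to ionise the tertiary benzyl ether, and the carbinol C–O bond is not cleaved.

**Step 7**
Reactants: 9 (2R)-3-(benzyloxy)-3-methylbutane-1,2-diol
Product: 11 (2R)-2-[2-(benzyloxy)propan-2-yl]oxirane, via primary tosylate 10 (not isolated)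
Conditions: TsCl (1.05 equiv), Et3N, DMAP (cat.), CH2Cl2, 0 °C; then K2CO3, MeOH, rt
Reagents that add atoms: none
Why: Selective sulfonylation of the primary hydroxyl (the secondary one is flanked by a quaternary carbon) followed by intramolecular Williamson (3-exo-tet) displacement by the secondary alkoxide closes the epoxide at the primary carbon, so the C2–O bond is never broken and the (R) configuration is retained.

**Step 8**
Reactants: 5 1-[2,4-bis(benzyloxy)-6-iodophenyl]-3-methylbutan-1-one; 11 (2R)-2-[2-(benzyloxy)propan-2-yl]oxirane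
Product: 12 1-[(2R)-4,6-bis(benzyloxy)-2-[2-(benzyloxy)propan-2-yl]-2,3-dihydro-1-benzofuran-7-yl]-3-methylbutan-1-one
Conditions: Pd(OAc)2 (10 mol %), RuPhos (20 mol %), norbornene (50 mol %), Cs2CO3 (2 equiv), 11 (2.5 equiv), 1,4-dioxane, 100 °C
Reagents that add atoms: none
Why: Oxidative addition of 5 to zerovalent palladium, norbornene insertion and carbonate-assisted palladation of the one free ortho C–H give an aryl–norbornyl palladacycle of divalent palladium, which opens epoxide 11 at its CH2 carbon through tetravalent palladium and forms the aryl–CH2 bond by reductive elimination. With both ortho positions now substituted, norbornene is expelled by β-carbon elimination and ring B closes at the ipso carbon by C–O reductive elimination from the aryl(alkoxo)palladium chelate, an intramolecular etherification that makes the five-membered ring. The closest known reaction is the Catellani-type annulation of ortho-substituted aryl iodides with terminal epoxides to 2,3-dihydrobenzofurans. No stereocentre is created: C2 is the epoxide carbon whose C–O bond is never broken, so the (R) configuration of 11 is carried over. The step needs attack at the CH2 and not the CH terminus, which the quaternary C(CH3)2OBn neighbour enforces, and a single ortho alkylation with the oxygen ending next to the acyl group, which the isovaleryl group secures by occupying the other ortho position. The C–H to be palladated lies beside a benzyloxy-bearing carbon, which is the demanding element of the step.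

**Step 9**
Reactants: 12 1-[(2R)-4,6-bis(benzyloxy)-2-[2-(benzyloxy)propan-2-yl]-2,3-dihydro-1-benzofuran-7-yl]-3-methylbutan-1-one
Product: 13 1-[(2R)-4,6-dihydroxy-2-(2-hydroxypropan-2-yl)-2,3-dihydro-1-benzofuran-7-yl]-3-methylbutan-1-one
Conditions: H2 (1 atm), Pd(OH)2/C, EtOAc–MeOH, rt
Reagents that add atoms: none
Why: Catalytic hydrogenolysis should cleave all three benzylic C–O bonds (two aryl benzyl ethers and the tertiary alkyl benzyl ether), while the hydrogen-bonded aryl ketone and the aryl alkyl ether of ring B are not reduced at one atmosphere.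

**Step 10**
Reactants: 13 1-[(2R)-4,6-dihydroxy-2-(2-hydroxypropan-2-yl)-2,3-dihydro-1-benzofuran-7-yl]-3-methylbutan-1-one; 14 1-bromo-3-methylbut-2-ene
Product: 16 (2R)-6-hydroxy-2-(2-hydroxypropan-2-yl)-7-(3-methylbutanoyl)-5,5-bis(3-methylbut-2-en-1-yl)-2,3-dihydro-1-benzofuran-4(5H)-one, via monoprenyl diphenol 15 (not isolated)
Conditions: NaOMe (3 equiv), 14 (2.5 equiv), MeOH, 0 °C to rt; then dilute HCl
Reagents that add atoms: none
Why: Base-mediated dearomative C-alkylation of an acylphloroglucinol-type phenoxide (the reaction used for hop β-acids) should prenylate C5, the only unsubstituted ring carbon and one flanked by two phenoxide oxygens, first to 15 and then a second time with loss of aromaticity, the protic solvent favouring C- over O-alkylation; C5 carries two identical groups and is no stereocentre, and C2 is untouched.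

**Compound list**

1 | 1-iodo-3,5-dimethoxybenzene | COc1cc(I)cc(OC)c1 | starting material
2 | 3-methylbutanoyl chloride (isovaleryl chloride) | CC(C)CC(Cl)=O | starting material
3 | 1-(2-iodo-4,6-dimethoxyphenyl)-3-methylbutan-1-one | CC(C)CC(=O)c1c(I)cc(OC)cc1OC | intermediate
4 | 1-(2,4-dihydroxy-6-iodophenyl)-3-methylbutan-1-one | CC(C)CC(=O)c1c(I)cc(O)cc1O | intermediate
5 | 1-[2,4-bis(benzyloxy)-6-iodophenyl]-3-methylbutan-1-one | CC(C)CC(=O)c1c(I)cc(OCc2ccccc2)cc1OCc3ccccc3 | intermediate
6 | methyl (4R)-2,2-dimethyl-1,3-dioxolane-4-carboxylate (methyl (R)-glycerate acetonide) | COC(=O)[C@H]1COC(C)(C)O1 | starting material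
7 | 2-[(4R)-2,2-dimethyl-1,3-dioxolan-4-yl]propan-2-ol | CC(C)(O)[C@H]1COC(C)(C)O1 | intermediate
8 | (4R)-4-[2-(benzyloxy)propan-2-yl]-2,2-dimethyl-1,3-dioxolane | CC(C)(OCc2ccccc2)[C@H]1COC(C)(C)O1 | intermediate
9 | (2R)-3-(benzyloxy)-3-methylbutane-1,2-diol | CC(C)(OCc1ccccc1)[C@H](O)CO | intermediate
10 | (2R)-3-(benzyloxy)-2-hydroxy-3-methylbutyl 4-methylbenzenesulfonate | CC(C)(OCc1ccccc1)[C@H](O)COS(=O)(=O)c1ccc(C)cc1 | intermediate (not isolated)
11 | (2R)-2-[2-(benzyloxy)propan-2-yl]oxirane | CC(C)(OCc2ccccc2)[C@H]1CO1 | intermediate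
12 | 1-[(2R)-4,6-bis(benzyloxy)-2-[2-(benzyloxy)propan-2-yl]-2,3-dihydro-1-benzofuran-7-yl]-3-methylbutan-1-one | CC(C)CC(=O)c1c(OCc3ccccc3)cc(OCc4ccccc4)c2c1O[C@@H](C(C)(C)OCc5ccccc5)C2 | intermediate
13 | 1-[(2R)-4,6-dihydroxy-2-(2-hydroxypropan-2-yl)-2,3-dihydro-1-benzofuran-7-yl]-3-methylbutan-1-one | CC(C)CC(=O)c1c(O)cc(O)c2c1O[C@@H](C(C)(C)O)C2 | intermediate
14 | 1-bromo-3-methylbut-2-ene (prenyl bromide) | CC(C)=CCBr | starting material
15 | 1-[(2R)-4,6-dihydroxy-2-(2-hydroxypropan-2-yl)-5-(3-methylbut-2-en-1-yl)-2,3-dihydro-1-benzofuran-7-yl]-3-methylbutan-1-one | CC(C)CC(=O)c1c(O)c(CC=C(C)C)c(O)c2c1O[C@@H](C(C)(C)O)C2 | intermediate (not isolated)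
16 | (2R)-6-hydroxy-2-(2-hydroxypropan-2-yl)-7-(3-methylbutanoyl)-5,5-bis(3-methylbut-2-en-1-yl)-2,3-dihydro-1-benzofuran-4(5H)-one | CC(C)=CCC1(CC=C(C)C)C(=O)C2=C(O[C@@H](C(C)(C)O)C2)C(C(=O)CC(C)C)=C1O | target

**Step count**

Total: 10 steps. Longest linear sequence: 7 steps (steps 4 to 10, from 6 to 16). The arene branch (steps 1 to 3) joins at step 8.

**Steps most likely to fail**

1. Step 8. The ortho C–H palladation has to take place beside the benzyloxy-bearing carbon. If it is too slow, the arylpalladium species may be reduced or may couple at the ipso carbon alone, and the epoxide may be consumed by iodide or carbonate. The fallback sets out from 5 and comes back to the route at 13; it builds the C3–C3a bond by sigmatropic rearrangement and the O1–C2 bond by epoxide opening.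
   - Copper-catalysed hydroxylation of 5 (CuI, 1,10-phenanthroline, KOH, DMSO–H2O, 100 °C) should give 1-[2,4-bis(benzyloxy)-6-hydroxyphenyl]-3-methylbutan-1-one F1.
   - Pd(PPh3)4-catalysed O-allylation with tert-butyl 2-methylbut-3-en-2-yl carbonate should give the 1,1-dimethylallyl aryl ether F2.
   - Aromatic Claisen rearrangement (toluene, 110 °C) should deliver the allyl unit, as a prenyl group, to the only free ortho carbon and give the ortho-prenyl phenol F3.
   - Acetylation (Ac2O, DMAP, Et3N) should give the aryl acetate F4, which protects the phenol from the oxidant.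
   - Shi epoxidation (KHSO5, K2CO3 buffer, MeCN–dimethoxymethane, 0 °C) with the enantiomer of the fructose-derived ketone that delivers the (S)-epoxide (expected to be the one from L-fructose) should give the epoxy acetate F5.
   - K2CO3 in MeOH should remove the acetate to the epoxy phenol F6, which is not isolated. Its phenoxide should open the epoxide 5-exo at the secondary carbon with inversion, giving the (2R)-dihydrobenzofuran F7.
   - Hydrogenolysis of the two benzyl ethers of F7 (H2, Pd(OH)2/C) should give 13.

2. Step 10. O-Prenylation of the phenoxides and solvolysis of the allylic bromide may outrun the second C-alkylation, so that the reaction stalls at the monoprenyl stage or drains into aryl ethers. The fallback sets out from 13 and comes back at 16; it separates C–C bond formation from installation of the trisubstituted alkenes.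
   - Tsuji–Trost allylation (Pd(PPh3)4, allyl methyl carbonate, THF, rt) uses a soft π-allylpalladium electrophile that reacts at carbon. It should pass through the monoallyl diphenol F8 and give the 5,5-diallyl dienone F9.
   - Cross-metathesis with excess 2-methylbut-2-ene (second-generation Grubbs catalyst, CH2Cl2, 40 °C) should convert both allyl groups into prenyl groups, by way of the allyl prenyl intermediate F10, and give 16.

3. Step 1. Regiocontrol in the electrophilic substitution may be incomplete, with part of the acylation going to the carbon between the two methoxy groups, and the strong Lewis acid may cause migration or loss of iodine. The fallback sets out from 1 and comes back at 3; it uses a bulkier, milder electrophile and assembles the ketone in two carbon–carbon bond formations.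
   - Vilsmeier–Haack formylation (POCl3, DMF, 0 to 80 °C) should give the aryl iminium salt F11, and aqueous work-up should hydrolyse it to 2-iodo-4,6-dimethoxybenzaldehyde F12.
   - Addition of isobutylmagnesium bromide (i-BuMgBr, THF, −78 °C), where carbonyl addition is faster than iodine–magnesium exchange, should give the secondary alcohol F13.
   - Oxidation with Dess–Martin periodinane (CH2Cl2, rt) should give 3.

**Further compounds**

F1 | step 8 | 1-[2,4-bis(benzyloxy)-6-hydroxyphenyl]-3-methylbutan-1-one | CC(C)CC(=O)c1c(O)cc(OCc2ccccc2)cc1OCc3ccccc3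
F2 | step 8 | 1-{2,4-bis(benzyloxy)-6-[(2-methylbut-3-en-2-yl)oxy]phenyl}-3-methylbutan-1-one | CC(C)CC(=O)c1c(OC(C)(C)C=C)cc(OCc2ccccc2)cc1OCc3ccccc3
F3 | step 8 | 1-[4,6-bis(benzyloxy)-2-hydroxy-3-(3-methylbut-2-en-1-yl)phenyl]-3-methylbutan-1-one | CC(C)CC(=O)c1c(O)c(CC=C(C)C)c(OCc2ccccc2)cc1OCc3ccccc3
F4 | step 8 | 3,5-bis(benzyloxy)-2-(3-methylbutanoyl)-6-(3-methylbut-2-en-1-yl)phenyl acetate | CC(C)CC(=O)c1c(OC(C)=O)c(CC=C(C)C)c(OCc2ccccc2)cc1OCc3ccccc3
F5 | step 8 | 3,5-bis(benzyloxy)-2-{[(2S)-3,3-dimethyloxiran-2-yl]methyl}-6-(3-methylbutanoyl)phenyl acetate | CC(C)CC(=O)c1c(OC(C)=O)c(C[C@@H]2OC2(C)C)c(OCc3ccccc3)cc1OCc4ccccc4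
F6 | step 8 | 1-[4,6-bis(benzyloxy)-3-{[(2S)-3,3-dimethyloxiran-2-yl]methyl}-2-hydroxyphenyl]-3-methylbutan-1-one | CC(C)CC(=O)c1c(O)c(C[C@@H]2OC2(C)C)c(OCc3ccccc3)cc1OCc4ccccc4
F7 | step 8 | 1-[(2R)-4,6-bis(benzyloxy)-2-(2-hydroxypropan-2-yl)-2,3-dihydro-1-benzofuran-7-yl]-3-methylbutan-1-one | CC(C)CC(=O)c1c(OCc3ccccc3)cc(OCc4ccccc4)c2c1O[C@@H](C(C)(C)O)C2
F8 | step 10 | 1-[(2R)-4,6-dihydroxy-2-(2-hydroxypropan-2-yl)-5-(prop-2-en-1-yl)-2,3-dihydro-1-benzofuran-7-yl]-3-methylbutan-1-one | CC(C)CC(=O)c1c(O)c(CC=C)c(O)c2c1O[C@@H](C(C)(C)O)C2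
F9 | step 10 | (2R)-6-hydroxy-2-(2-hydroxypropan-2-yl)-7-(3-methylbutanoyl)-5,5-di(prop-2-en-1-yl)-2,3-dihydro-1-benzofuran-4(5H)-one | C=CCC1(CC=C)C(=O)C2=C(O[C@@H](C(C)(C)O)C2)C(C(=O)CC(C)C)=C1O
F10 | step 10 | (2R)-6-hydroxy-2-(2-hydroxypropan-2-yl)-7-(3-methylbutanoyl)-5-(3-methylbut-2-en-1-yl)-5-(prop-2-en-1-yl)-2,3-dihydro-1-benzofuran-4(5H)-one (both C5 epimers) | C=CCC1(CC=C(C)C)C(=O)C2=C(O[C@@H](C(C)(C)O)C2)C(C(=O)CC(C)C)=C1O
F11 | step 1 | [(2-iodo-4,6-dimethoxyphenyl)methylidene]dimethylazanium chloride | C[N+](C)=Cc1c(I)cc(OC)cc1OC.[Cl-]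
F12 | step 1 | 2-iodo-4,6-dimethoxybenzaldehyde | O=Cc1c(I)cc(OC)cc1OC
F13 | step 1 | 1-(2-iodo-4,6-dimethoxyphenyl)-3-methylbutan-1-ol (racemic) | CC(C)CC(O)c1c(I)cc(OC)cc1OC
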